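**Strategy.** Ring D (C8, C14, C13, C16, C15) plus C9 is carried as the benzene ring of an indanone whose five-membered ring is ring B. Oxidative dearomatisation gives a masked o-benzoquinone, and its diene C9=C8–C14=C13 takes up methyl vinyl ketone in a Diels–Alder reaction: C9–C11 and C12–C13 form together, close ring C and set C9, C12 and C13, exploiting the oxygenated C12–C13 edge of ring C. A later radical 1,2-shift of the C15 acyl group from C9 to C8 turns the bicyclo[2.2.2]octenone into the bicyclo[3.2.1]octane of rings C and D. The precursor is a 7-hydroxy-6-methoxy-5-alkoxyindane ketal carrying the C6 ester. Ring A and the lactone are built last on the C10 ketone.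

Key step: step 8

Remark: atoms carry the gibberellane numbers of the target (C7 carboxyl, C17 methylene, C18 methyl, C19 lactone carbonyl); β is the ring-B face bearing H5, H9 and C7; the diene-ligand enantiomer in step 1 is the one that delivers the S ester.

Step 1
Reactants: 1 (3,4,5-trimethoxyphenyl)boronic acid; 2 di-tert-butyl fumarate
Product: 3 di-tert-butyl (S)-2-(3,4,5-trimethoxyphenyl)succinate
Conditions: [RhCl(C2H4)2]2 (cat.), chiral 2,5-diphenylbicyclo[2.2.2]octa-2,5-diene ligand, KOH (cat.), dioxane/H2O, 50 °C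
Reagents that add atoms: none
Why: Rhodium-catalysed asymmetric conjugate addition of the arylboronic acid to the fumarate should give the arylsuccinate, the chiral diene ligand setting the benzylic stereocentre that becomes C6.

Step 2
Reactants: 3 di-tert-butyl (S)-2-(3,4,5-trimethoxyphenyl)succinate
Product: 5 (S)-4,5,6-trimethoxy-3-oxoindane-1-carboxylic acid, via diacid 4 (not isolated)
Conditions: P2O5 in MeSO3H, 50 °C
Reagents that add atoms: none
Why: Acidolysis of the tert-butyl esters and intramolecular Friedel–Crafts acylation by the CH2CO2H arm, the only one able to close a five-membered ring, should give the indanone (ketone = C10, CH2 = C5, CH(CO2H) = C6) without touching the stereocentre.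

Step 3
Reactants: 5 (S)-4,5,6-trimethoxy-3-oxoindane-1-carboxylic acid
Product: 6 (S)-4-hydroxy-5,6-dimethoxy-3-oxoindane-1-carboxylic acid
Conditions: BCl3 (1.1 equiv), CH2Cl2, −78 → 0 °C, aqueous work-up
Reagents that add atoms: none
Why: Chelation-directed Lewis-acid demethylation should cleave only the methoxy group peri to the ketone, which becomes the C15 oxygen.

Step 4
Reactants: 6 (S)-4-hydroxy-5,6-dimethoxy-3-oxoindane-1-carboxylic acid
Product: 7 (S)-4,6-dihydroxy-5-methoxy-3-oxoindane-1-carboxylic acid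
Conditions: NaSEt (excess), DMF, 110 °C, then aqueous HCl
Reagents that add atoms: none
Why: Nucleophilic demethylation (SN2 at methyl) by thiolate should take the methoxy group para to the ketone-bearing carbon (the C13 oxygen), whose phenoxide is the best leaving group, and leave the C16 methoxy group.

Step 5
Reactants: 7 (S)-4,6-dihydroxy-5-methoxy-3-oxoindane-1-carboxylic acid
Product: 8 2-(trimethylsilyl)ethyl (S)-4,6-dihydroxy-5-methoxy-3-oxoindane-1-carboxylate
Conditions: 2-(trimethylsilyl)ethyl 2,2,2-trichloroacetimidate, toluene, 90 °C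
Reagents that add atoms: 2-(trimethylsilyl)ethyl 2,2,2-trichloroacetimidate, C[Si](C)(C)CCOC(=N)C(Cl)(Cl)Cl
Why: Promoter-free imidate esterification alkylates the carboxylic acid and should leave the less acidic phenols untouched.

Step 6
Reactants: 8 2-(trimethylsilyl)ethyl (S)-4,6-dihydroxy-5-methoxy-3-oxoindane-1-carboxylate
Product: 9 2-(trimethylsilyl)ethyl (S)-4-hydroxy-5-methoxy-6-(4-methoxybenzyloxy)-3-oxoindane-1-carboxylate
Conditions: 4-methoxybenzyl chloride, K2CO3, acetone, 50 °C
Reagents that add atoms: 4-methoxybenzyl chloride, COc1ccc(CCl)cc1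
Why: Williamson etherification should occur only at the free C13 phenol, the C15 phenol being deactivated by its hydrogen bond to the ketone.

Step 7
Reactants: 9 2-(trimethylsilyl)ethyl (S)-4-hydroxy-5-methoxy-6-(4-methoxybenzyloxy)-3-oxoindane-1-carboxylate
Product: 10 phenol ketal (C10 ketone of 9 as 1,3-dioxolane)
Conditions: Me3SiOCH2CH2OSiMe3, Me3SiOTf (cat.), CH2Cl2, −20 °C → rt
Reagents that add atoms: 1,2-bis(trimethylsilyloxy)ethane, C[Si](C)(C)OCCO[Si](C)(C)C
Why: Silyl-triflate-catalysed ketalisation masks the C10 ketone so that C9 is not an acyl-bearing, deactivated diene terminus in step 8 and both faces next to C9 stay equivalent.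

Step 8
Reactants: 10 phenol ketal; 11 methyl vinyl ketone
Product: 13 endo-acetyl bicyclo[2.2.2]octenone adduct, via masked o-benzoquinone 12 (not isolated)
Conditions: PhI(OAc)2, MeOH, 11 (excess), 0 → 40 °C
Reagents that add atoms: methanol, CO
Why: PhI(OAc)2 oxidises the phenol to a phenoxonium ion that methanol traps at the methoxy-bearing C16, giving the 6,6-dimethoxycyclohexa-2,4-dienone 12, whose diene C9=C8–C14=C13 then adds the C=C of 11 (oxidative dearomatisation followed by Diels–Alder reaction of a masked o-benzoquinone). The six-membered ring C8–C9–C11–C12–C13–C14 is closed by this bimolecular, suprafacial [4+2] cycloaddition, which forms C9–C11 and C12–C13 and leaves the C8=C14 bridge of a bicyclo[2.2.2]octenone. The C13 alkoxy group makes 12 a vinylogous ester, nucleophilic at C9 and electrophilic at C13, so the unsubstituted carbon of 11 should bond to C9 and the acyl-bearing carbon to C13. The dienophile should approach the face anti to the C6 ester on the adjoining ring, which sets C9 and C13 relative to C6. The acetyl group should take the endo position, syn to the C8=C14 bridge, which sets C12 in the orientation of the later 12α oxygen. The step needs cycloaddition to outrun dimerisation of the dienone, which the fully substituted C8 and C9 positions should secure.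

Step 9
Reactants: 13 endo-acetyl bicyclo[2.2.2]octenone adduct
Product: 14 bicyclo[3.2.1]octanone diketone
Conditions: Fe(acac)3 (cat.), PhSiH3, EtOH, 60 °C
Reagents that add atoms: none
Why: Metal-hydride hydrogen-atom transfer to C14 gives the tertiary C8 radical, which undergoes a Dowd–Beckwith 1,2-acyl shift (3-exo attack on the C15 carbonyl, then cleavage of C9–C15) on the face where C15 already lies, making C8 quaternary with C15 β and C14 α, and the C9 radical should then take hydrogen on the face away from the syn-axial C12 acetyl group to give the cis-fused 9β-H.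

Step 10
Reactants: 14 bicyclo[3.2.1]octanone diketone
Product: 15 12α-acetate
Conditions: mCPBA, NaHCO3, CH2Cl2, rt
Reagents that add atoms: 3-chloroperoxybenzoic acid, OOC(=O)c1cccc(Cl)c1
Why: Baeyer–Villiger oxidation with migration of the secondary C12 carbon and retention of configuration turns the acetyl group into the 12α acetate, the C15 ring ketone being shielded by the quaternary C8 and the C16 ketal.

Step 11
Reactants: 15 12α-acetate
Product: 17 15-ketone with C16 methylene, via monomethoxy ketone 16 (not isolated)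
Conditions: SmI2 (excess), THF/MeOH, −78 °C
Reagents that add atoms: none
Why: Reductive cleavage of α-alkoxy ketones by SmI2 (ketyl formation and β-elimination of methoxide, twice) should remove both methoxy groups at C16 and leave the acetate, the ketal and the esters.

Step 12
Reactants: 17 15-ketone with C16 methylene
Product: 19 15-oxo-16-methylene enone, via Mannich base 18 (not isolated)
Conditions: (CH2O)n, iPr2NH2+ CF3CO2−, THF, 65 °C
Reagents that add atoms: formaldehyde (as paraformaldehyde), C=O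
Why: Amine-salt-mediated α-methylenation (Mannich condensation, then elimination of the amine) can occur only at C16, the sole enolisable position of the only ketone.

Step 13
Reactants: 19 15-oxo-16-methylene enone
Product: 21 12α,15β-diol, via 15β-ol 12-acetate 20 (not isolated)
Conditions: NaBH4, CeCl3·7H2O, MeOH, −78 → 0 °C; then K2CO3 (cat.), rt
Reagents that add atoms: none
Why: Luche 1,2-reduction should deliver hydride to C15 from the exo face (the side of the C14 bridge) to give the endo 15β-alcohol, and carbonate-catalysed methanolysis then removes the C12 acetate.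

Step 14
Reactants: 21 12α,15β-diol
Product: 22 bis-TBS ether
Conditions: tBuMe2SiOTf, 2,6-lutidine, CH2Cl2, −78 → 0 °C
Reagents that add atoms: tert-butyldimethylsilyl triflate, CC(C)(C)[Si](C)(C)OS(=O)(=O)C(F)(F)F
Why: Silyl triflate silylation protects both hindered secondary alcohols, with no change at any stereocentre.

Step 15
Reactants: 22 bis-TBS ether
Product: 23 C10 ketone
Conditions: PPTS, acetone/H2O, 50 °C
Reagents that add atoms: water, O
Why: Mild acid-catalysed ketal hydrolysis frees the C10 ketone under conditions that should spare the silyl ethers, the 4-methoxybenzyl ether and the ester and not epimerise C9.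

Step 16
Reactants: 23 C10 ketone; 24 methyl (S)-2-(trifluoromethylsulfonyloxy)propanoate
Product: 25 C5-alkylated keto diester
Conditions: LiN(iPr)2, THF, −78 °C; then 24, −78 → −30 °C
Reagents that add atoms: none
Why: Kinetic enolisation occurs at the C5 methylene rather than the hindered C9 methine, and SN2 alkylation (inversion at the lactate carbon) should occur anti to the C6 ester, placing the C4 side chain α on C5.

Step 17
Reactants: 25 C5-alkylated keto diester
Product: 27 19,10-lactone, via vinyl carbinol 26 (not isolated)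
Conditions: CH2=CHMgBr, CeCl3, THF, −78 °C → rt
Reagents that add atoms: vinylmagnesium bromide, C=C[Mg]Br
Why: Organocerium 1,2-addition to the C10 ketone from the β face, anti to the α substituents on both C5 and C9, puts the alkoxide α and cis to the propanoate, so that it lactonises onto C19 with loss of methoxide.

Step 18
Reactants: 27 19,10-lactone
Product: 28 13-hydroxy lactone
Conditions: DDQ, CH2Cl2/pH 7 buffer, 0 °C → rt
Reagents that add atoms: none
Why: Oxidative cleavage of the 4-methoxybenzyl ether by DDQ frees the C13 hydroxyl before an oxidisable allylic alcohol is present.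

Step 19
Reactants: 28 13-hydroxy lactone; 29 acrolein
Product: 30 aldol adduct
Conditions: LiN(iPr)2 (2.2 equiv), THF, −78 °C; then 29
Reagents that add atoms: none
Why: The lithium lactone enolate should add 1,2 to acrolein on the convex face of the cis-fused bicyclic lactone (setting C4 with the methyl group concave) through a chair Zimmerman–Traxler aldol transition state in which the enolate methyl group, cis to OLi, ends syn to the new hydroxyl, which corresponds to 3β-OH.

Step 20
Reactants: 30 aldol adduct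
Product: 31 12,15-bis-O-TBS 2-(trimethylsilyl)ethyl ester of the target
Conditions: (H2IMes)(PCy3)Cl2Ru=CHPh (second-generation Grubbs catalyst, cat.), CH2Cl2, 40 °C
Reagents that add atoms: none
Why: Ring-closing metathesis of the two vinyl groups closes ring A with the C1=C2 double bond, the hindered 1,1-disubstituted C16 methylene staying out of the reaction.

Step 21
Reactants: 31 12,15-bis-O-TBS 2-(trimethylsilyl)ethyl ester of the target
Product: 32 12α,15β-dihydroxygibberellic acid (the target gibberellin)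
Conditions: Bu4NF, AcOH, THF, rt → 40 °C
Reagents that add atoms: none
Why: Fluoride cleaves both silyl ethers and, by β-elimination, the 2-(trimethylsilyl)ethyl ester under buffered conditions that should not isomerise the allylic lactone.

**Compound list**

1 | (3,4,5-trimethoxyphenyl)boronic acid | OB(O)c1cc(OC)c(OC)c(OC)c1 | starting material
2 | di-tert-butyl fumarate | CC(C)(C)OC(=O)/C=C/C(=O)OC(C)(C)C | starting material
3 | di-tert-butyl (S)-2-(3,4,5-trimethoxyphenyl)succinate | CC(C)(C)OC(=O)C[C@@H](c1cc(OC)c(OC)c(OC)c1)C(=O)OC(C)(C)C | intermediate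
4 | (S)-2-(3,4,5-trimethoxyphenyl)succinic acid (not isolated) | OC(=O)C[C@@H](c1cc(OC)c(OC)c(OC)c1)C(=O)O | intermediate
5 | (S)-4,5,6-trimethoxy-3-oxoindane-1-carboxylic acid | COc1cc2c(c(OC)c1OC)C(=O)C[C@@H]2C(=O)O | intermediate
6 | (S)-4-hydroxy-5,6-dimethoxy-3-oxoindane-1-carboxylic acid | COc1cc2c(c(O)c1OC)C(=O)C[C@@H]2C(=O)O | intermediate
7 | (S)-4,6-dihydroxy-5-methoxy-3-oxoindane-1-carboxylic acid | COc1c(O)cc2c(c1O)C(=O)C[C@@H]2C(=O)O | intermediate
8 | 2-(trimethylsilyl)ethyl (S)-4,6-dihydroxy-5-methoxy-3-oxoindane-1-carboxylate | COc1c(O)cc2c(c1O)C(=O)C[C@@H]2C(=O)OCC[Si](C)(C)C | intermediate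
9 | 2-(trimethylsilyl)ethyl (S)-4-hydroxy-5-methoxy-6-(4-methoxybenzyloxy)-3-oxoindane-1-carboxylate | COc1c(OCc2ccc(OC)cc2)cc2c(c1O)C(=O)C[C@@H]2C(=O)OCC[Si](C)(C)C | intermediate
10 | phenol ketal: 2-(trimethylsilyl)ethyl (S)-7'-hydroxy-6'-methoxy-5'-(4-methoxybenzyloxy)spiro[1,3-dioxolane-2,1'-indane]-3'-carboxylate | COc1c(OCc2ccc(OC)cc2)cc2c(c1O)C1(OCCO1)C[C@@H]2C(=O)OCC[Si](C)(C)C | intermediate
11 | methyl vinyl ketone (but-3-en-2-one) | CC(=O)C=C | starting material
12 | masked o-benzoquinone (not isolated): 6,6-dimethoxycyclohexa-2,4-dienone with C15 ketone, C16 dimethyl ketal, C13 4-methoxybenzyloxy group, fused at C8–C9 to ring B (C10 dioxolane, 6S ester) | COC1(OC)C(OCc2ccc(OC)cc2)=CC2=C(C1=O)C1(OCCO1)C[C@@H]2C(=O)OCC[Si](C)(C)C | intermediate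
13 | Diels–Alder adduct: bicyclo[2.2.2]oct-5-en-2-one with bridgehead C9 (bearing C15 ketone, C11, spiro-ketal C10), bridgehead C13 (4-methoxybenzyloxy, C16 dimethyl ketal, C12), endo acetyl on C12, C8=C14, C11 anti to the C6 ester | COC1(OC)C(=O)[C@]23C4(OCCO4)C[C@H](C(=O)OCC[Si](C)(C)C)C2=C[C@@]1(OCc5ccc(OC)cc5)[C@@H](C(C)=O)C3 | intermediate
14 | bicyclo[3.2.1]octanone: C15 ketone on quaternary C8 (C15 β, C14 α), 9β-H, C12 acetyl, C16 dimethyl ketal | COC1(OC)C(=O)[C@]23C[C@@]1(OCc4ccc(OC)cc4)[C@@H](C(C)=O)C[C@H]2C5(OCCO5)C[C@@H]3C(=O)OCC[Si](C)(C)C | intermediate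
15 | 12α-acetate of 14 (acetyl replaced by acetoxy) | COC1(OC)C(=O)[C@]23C[C@@]1(OCc4ccc(OC)cc4)[C@@H](OC(C)=O)C[C@H]2C5(OCCO5)C[C@@H]3C(=O)OCC[Si](C)(C)C | intermediate
16 | 16-monomethoxy 15-ketone (not isolated, C16 epimers) | COC1C(=O)[C@]23C[C@@]1(OCc4ccc(OC)cc4)[C@@H](OC(C)=O)C[C@H]2C5(OCCO5)C[C@@H]3C(=O)OCC[Si](C)(C)C | intermediate
17 | 15-ketone with C16H2, 12α-acetate, 13-(4-methoxybenzyl) ether, C10 dioxolane | C1C(=O)[C@]23C[C@@]1(OCc4ccc(OC)cc4)[C@@H](OC(C)=O)C[C@H]2C5(OCCO5)C[C@@H]3C(=O)OCC[Si](C)(C)C | intermediate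
18 | Mannich base (not isolated): 17 with CH2N(iPr)2 on C16 | CC(C)N(CC1C(=O)[C@]23C[C@@]1(OCc4ccc(OC)cc4)[C@@H](OC(C)=O)C[C@H]2C5(OCCO5)C[C@@H]3C(=O)OCC[Si](C)(C)C)C(C)C | intermediate
19 | 15-oxo-16-methylene enone | C=C1C(=O)[C@]23C[C@@]1(OCc4ccc(OC)cc4)[C@@H](OC(C)=O)C[C@H]2C5(OCCO5)C[C@@H]3C(=O)OCC[Si](C)(C)C | intermediate
20 | 15β-ol 12α-acetate (not isolated) | C=C1[C@@H](O)[C@]23C[C@@]1(OCc4ccc(OC)cc4)[C@@H](OC(C)=O)C[C@H]2C5(OCCO5)C[C@@H]3C(=O)OCC[Si](C)(C)C | intermediate
21 | 12α,15β-diol | C=C1[C@@H](O)[C@]23C[C@@]1(OCc4ccc(OC)cc4)[C@@H](O)C[C@H]2C5(OCCO5)C[C@@H]3C(=O)OCC[Si](C)(C)C | intermediate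
22 | 12α,15β-bis(tert-butyldimethylsilyl) ether | C=C1[C@@H](O[Si](C)(C)C(C)(C)C)[C@]23C[C@@]1(OCc4ccc(OC)cc4)[C@@H](O[Si](C)(C)C(C)(C)C)C[C@H]2C5(OCCO5)C[C@@H]3C(=O)OCC[Si](C)(C)C | intermediate
23 | C10 ketone (ring B cyclopentanone, C5H2, 9β-H) | C=C1[C@@H](O[Si](C)(C)C(C)(C)C)[C@]23C[C@@]1(OCc4ccc(OC)cc4)[C@@H](O[Si](C)(C)C(C)(C)C)C[C@H]2C(=O)C[C@@H]3C(=O)OCC[Si](C)(C)C | intermediate
24 | methyl (S)-2-(trifluoromethylsulfonyloxy)propanoate | C[C@H](OS(=O)(=O)C(F)(F)F)C(=O)OC | starting material
25 | keto diester: 23 with a CH(CH3)CO2Me group α on C5 (5β-H, trans to the C6 ester) | C=C1[C@@H](O[Si](C)(C)C(C)(C)C)[C@]23C[C@@]1(OCc4ccc(OC)cc4)[C@@H](O[Si](C)(C)C(C)(C)C)C[C@H]2C(=O)[C@@H]([C@H](C)C(=O)OC)[C@@H]3C(=O)OCC[Si](C)(C)C | intermediate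
26 | vinyl carbinol (not isolated): C10 with α-OH and β-vinyl | C=C1[C@@H](O[Si](C)(C)C(C)(C)C)[C@]23C[C@@]1(OCc4ccc(OC)cc4)[C@@H](O[Si](C)(C)C(C)(C)C)C[C@H]2[C@](O)(C=C)[C@@H]([C@H](C)C(=O)OC)[C@@H]3C(=O)OCC[Si](C)(C)C | intermediate
27 | 19,10-γ-lactone with C10 vinyl, C4 H and methyl (methyl on the concave face), 13-(4-methoxybenzyl) ether | C=C1[C@@H](O[Si](C)(C)C(C)(C)C)[C@]23C[C@@]1(OCc4ccc(OC)cc4)[C@@H](O[Si](C)(C)C(C)(C)C)C[C@H]2[C@@]1(C=C)OC(=O)[C@@H](C)[C@H]1[C@@H]3C(=O)OCC[Si](C)(C)C | intermediate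
28 | 13-hydroxy lactone | C=C1[C@@H](O[Si](C)(C)C(C)(C)C)[C@]23C[C@@]1(O)[C@@H](O[Si](C)(C)C(C)(C)C)C[C@H]2[C@@]1(C=C)OC(=O)[C@@H](C)[C@H]1[C@@H]3C(=O)OCC[Si](C)(C)C | intermediate
29 | acrolein (prop-2-enal) | C=CC=O | starting material
30 | aldol adduct: C4 quaternary (methyl, lactone carbonyl, C5, C3), C3 bearing OH (configured as 3β) and vinyl | C=C1[C@@H](O[Si](C)(C)C(C)(C)C)[C@]23C[C@@]1(O)[C@@H](O[Si](C)(C)C(C)(C)C)C[C@H]2[C@@]1(C=C)OC(=O)[C@](C)([C@@H](O)C=C)[C@H]1[C@@H]3C(=O)OCC[Si](C)(C)C | intermediate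
31 | 12,15-bis-O-TBS 2-(trimethylsilyl)ethyl ester of the target | C=C1[C@@H](O[Si](C)(C)C(C)(C)C)[C@]23C[C@@]1(O)[C@@H](O[Si](C)(C)C(C)(C)C)C[C@H]2[C@@]12C=C[C@H](O)[C@@](C)(C(=O)O1)[C@H]2[C@@H]3C(=O)OCC[Si](C)(C)C | intermediate
32 | 12α,15β-dihydroxygibberellic acid (the target gibberellin) | C=C1[C@@H](O)[C@]23C[C@@]1(O)[C@@H](O)C[C@H]2[C@@]12C=C[C@H](O)[C@@](C)(C(=O)O1)[C@H]2[C@@H]3C(=O)O | target

**Totals and risks**

Total step count: 21. Longest linear sequence: 21 steps (from 1 and 2 to 32; 11, 24 and 29 enter as commercial partners).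

Steps most likely to fail:

1. Step 8. The fully substituted push–pull dienone may add methyl vinyl ketone too slowly, so that decomposition of the dienone competes with cycloaddition. Fallback: starting from 10, the same oxidation is run with acrolein, a smaller and more electrophilic dienophile, which should give the endo aldehyde adduct F1. MeMgBr at −78 °C should add only to the aldehyde to give the 1-hydroxyethyl adduct F2, and Dess–Martin oxidation returns to the route at 13.

2. Step 9. Hydrogen-atom transfer from the iron hydride to the C8 radical may outrun the 1,2-acyl shift and simply hydrogenate the alkene. Fallback: starting from 13, Mukaiyama hydration (Co(acac)2, O2, PhSiH3) gives the tertiary C8 alcohol F3, and methyl oxalyl chloride with pyridine gives the mixed C8 methyl oxalate F4. Slow addition of Bu3SnH/AIBN in refluxing toluene then generates the same C8 radical at a very low concentration of hydrogen donor, so that the acyl shift precedes reduction; this returns to the route at 14.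

3. Step 16. Elimination of the secondary triflate or O-alkylation of the enolate may compete with C-alkylation. Fallback: starting from 23, the enolate is alkylated with the primary electrophile methyl bromoacetate to give the C5 acetate keto diester F5, and addition of CH2=CHMgBr/CeCl3 with lactonisation as in step 17 gives the C4-unsubstituted lactone F6. LiN(iPr)2 and MeI then introduce the methyl group on the convex face to give the C4-epimeric lactone F7, and DDQ as in step 18 gives the C4-epimeric 13-hydroxy lactone F8. Under the conditions of step 19 this is deprotonated to the same enolate as 28, and so returns to the route at 30.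

Further compounds
F1 | step 8 | endo-aldehyde Diels–Alder adduct (CHO in place of the acetyl group of 13) | COC1(OC)C(=O)[C@]23C4(OCCO4)C[C@H](C(=O)OCC[Si](C)(C)C)C2=C[C@@]1(OCc5ccc(OC)cc5)[C@@H](C=O)C3
F2 | step 8 | 1-hydroxyethyl adduct (carbinol epimers) | COC1(OC)C(=O)[C@]23C4(OCCO4)C[C@H](C(=O)OCC[Si](C)(C)C)C2=C[C@@]1(OCc5ccc(OC)cc5)[C@@H](C(C)O)C3
F3 | step 9 | C8 tertiary alcohol of the hydrated adduct (C8 epimers) | COC1(OC)C(=O)[C@]23C4(OCCO4)C[C@H](C(=O)OCC[Si](C)(C)C)C2(O)C[C@@]1(OCc5ccc(OC)cc5)[C@@H](C(C)=O)C3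
F4 | step 9 | C8 methyl oxalate of F3 | COC1(OC)C(=O)[C@]23C4(OCCO4)C[C@H](C(=O)OCC[Si](C)(C)C)C2(OC(=O)C(=O)OC)C[C@@]1(OCc5ccc(OC)cc5)[C@@H](C(C)=O)C3
F5 | step 16 | keto diester with CH2CO2Me α on C5 | C=C1[C@@H](O[Si](C)(C)C(C)(C)C)[C@]23C[C@@]1(OCc4ccc(OC)cc4)[C@@H](O[Si](C)(C)C(C)(C)C)C[C@H]2C(=O)[C@@H](CC(=O)OC)[C@@H]3C(=O)OCC[Si](C)(C)C
F6 | step 16 | 19,10-lactone with C4H2 and C10 vinyl | C=C1[C@@H](O[Si](C)(C)C(C)(C)C)[C@]23C[C@@]1(OCc4ccc(OC)cc4)[C@@H](O[Si](C)(C)C(C)(C)C)C[C@H]2[C@@]1(C=C)OC(=O)C[C@H]1[C@@H]3C(=O)OCC[Si](C)(C)C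
F7 | step 16 | C4 epimer of 27 (methyl on the convex face) | C=C1[C@@H](O[Si](C)(C)C(C)(C)C)[C@]23C[C@@]1(OCc4ccc(OC)cc4)[C@@H](O[Si](C)(C)C(C)(C)C)C[C@H]2[C@@]1(C=C)OC(=O)[C@H](C)[C@H]1[C@@H]3C(=O)OCC[Si](C)(C)C
F8 | step 16 | C4 epimer of 28 | C=C1[C@@H](O[Si](C)(C)C(C)(C)C)[C@]23C[C@@]1(O)[C@@H](O[Si](C)(C)C(C)(C)C)C[C@H]2[C@@]1(C=C)OC(=O)[C@H](C)[C@H]1[C@@H]3C(=O)OCC[Si](C)(C)C
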